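Fitting a first-order decay to X here treats [G] as a constant, and that is the pitfall: J is charged once, and I assume each E takes one G.

common to all: X 0.10 M; Q 0.10 M
- teal: J 0.11 M; L 1.3 mM; run made earlier
- ochre: J 0.11 M; L 2.8 mM; run made earlier
- flask: J 0.110 M; L 1.9 mM; time 8.0 min

| run | time / min | E / % |
|---|---|---|
| teal | 0.500 | 1.4 |
| teal | 1.50 | 3.7 |
| teal | 3.00 | 10.5 |
| teal | 5.00 | 16.1 |
| teal | 6.00 | 21.6 |
| ochre | 1.33 | 6.4 |
| ochre | 2.50 | 17.6 |
| ochre | 4.00 | 23.1 |
| ochre | 5.00 | 26.8 |
| ochre | 6.00 | 29.9 |

(each reading ± 1 percentage point)

- E at 8.0 min, in percent of the X and Q together charged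
- concentration of G in solution at 8.0 min, in percent of saturation

I assume the rate of E goes as [G][L][X]. Ochre gains 0.00680 M min⁻¹ around 5.00 min, when its E reading leaves [X] at 0.0464 M. If J is all dissolved and E is the sole sink, [G] is 0.0564 M, so a G lives 8.29 min there. Rescaled to this flask's [L] and charged [X], and multiplied by ln(2), this gives 3.93 min, the pseudo-first-order half-life of G, a reading that carries the scatter of the runs. With the rate proportional to [G], this half-life holds at any [G] while [L] and [X] are held, so you can count: 8.0 min is 2.04 half-lives. Counting the J charge as if it were dissolved at the start, which it is not, and holding [X] as charged, my rough figure for [G] in this flask at 8.0 min is 0.0268 M. The runs read E and not G, so this count gives no percentage of saturation.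

The forecast gave 28 % (25 % to 32 %) for E and 90 % (70 % to 100 %) of saturation for G, in its words “By then the demand for G is small and J is still in excess”.

The flask gives 27.4 % for E and 37.2 % of saturation for G.

    G + L + X → L + E (k = 16.0 L² mol⁻² s⁻¹)
    G + L + Q → L + D (k = 4.80 L² mol⁻² s⁻¹)
    J ⇌ G, rate k3*(cs3 - [G]) while solid is left; crystals form when [G] > cs3 (solubility = 0.0910 M, k = 0.0260 s⁻¹)

In this flask [G] stands at 0.0339 M, more than the 0.0268 M you counted. Now take the neighbouring flask with 0.066 M of J and the other charges and the time as before. The half-life stays 3.93 min and the count stays 2.04 half-lives, so you reckon [G] at 0.0160 M. That flask gives 0.0156 M at 8.00 min, with J at 0 % of its charge and E at 18.7 %.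

All runs were generated by integration from invented constants; scatter was added.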